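The benzene ring is made last. It is para-disubstituted, with the acyloxyethyl chain on C1', the hydroxyl on C4' and hydrogen on the other four carbons. This is the pattern of a 4-substituted cyclohex-2-enone, so the ring is cut at C1'–C6' and C2'–C3'. One operation, an amine-catalysed Michael addition to methyl vinyl ketone followed by aldol condensation, forms both bonds and closes the carbocycle. Its precursor is 4-oxobutyl pentacosanoate, a linear aldehyde that already carries the complete fatty ester and supplies C1' and C2'; the butenone supplies C3' to C6'. A final dehydrogenation unveils the phenol, so no protecting group is needed.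

Key step: step 3

Assumption (chemistry): the C25 ester intermediates are waxy and poorly soluble in cold or very polar media, so every step is planned at or above room temperature in THF, CH2Cl2, toluene or warm DMSO. The enone 9 is carried as a racemate because its only stereocentre becomes sp2 in step 4.

Step 1
Reactants: 1 pentacosanoic acid; 2 1,4-butanediol (8 equiv)
Product: 3 4-hydroxybutyl pentacosanoate
Conditions: DIC (N,N'-diisopropylcarbodiimide, 1.2 equiv), DMAP (0.2 equiv), THF, 40 °C
Reagents that add atoms: none
Why: Steglich esterification of a primary alcohol; the large excess of the symmetrical, water-soluble diol should keep diacylation statistically low, and the surplus diol is removed by aqueous washing.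

Step 2
Reactants: 3 4-hydroxybutyl pentacosanoate
Product: 4 4-oxobutyl pentacosanoate
Conditions: TEMPO (0.1 equiv), PhI(OAc)2 (1.2 equiv), CH2Cl2, 25 °C
Reagents that add atoms: none
Why: The TEMPO/PhI(OAc)2 (oxoammonium) oxidation of a primary alcohol should stop at the aldehyde in the absence of water and leave the ester untouched.

Step 3
Reactants: 4 4-oxobutyl pentacosanoate; 5 methyl vinyl ketone (1.5 equiv)
Product: 9 2-(4-oxocyclohex-2-en-1-yl)ethyl pentacosanoate (racemic), via diethyl enamine 6 (not isolated), via keto aldehyde 7 (not isolated), via ring ketol 8 (not isolated)
Conditions: Et2NH (0.3 equiv), toluene, 40 °C; then evaporate volatiles; TsOH·H2O (0.2 equiv), toluene, 80 °C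
Reagents that add atoms: none
Why: Diethylamine condenses reversibly with aldehyde 4 to the E-enamine 6, whose nucleophilic carbon (the future C1') adds to the terminal CH2 of 5 (the future C6'); the water released in enamine formation then hydrolyses the adduct, returning the amine and giving keto aldehyde 7. This is the amine-catalysed, Stork-type Michael addition of an unmodified aldehyde to a vinyl ketone followed by the aldol half of a Robinson annulation, a known sequence from linear aldehydes and methyl vinyl ketone to 4-substituted cyclohex-2-enones. Under acid the methyl-side enol of the ketone attacks the aldehyde carbon in a 6-(enolendo)-exo-trig closure that forms C2'–C3' and gives ketol 8, which dehydrates to the conjugated enone 9. The single new stereocentre (ring C1', the carbon bearing the side chain) is formed without any controlling element, so 9 should arise as a racemate, which is acceptable because this carbon becomes sp2 in step 4. The step needs mono-addition and one aldol pairing only: the first alkylation makes the α-carbon tertiary and so slows a second Michael addition, and every other enol/carbonyl pairing in 7 would close a four-membered ring. The ester oxygen sits on the γ-carbon of the aldehyde, so neither the enamine nor an enol can expel it by β-elimination, and the amine and sulfonic acid conditions should leave the ester intact.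

Step 4
Reactants: 9 2-(4-oxocyclohex-2-en-1-yl)ethyl pentacosanoate
Product: 11 2-(4-hydroxyphenyl)ethyl pentacosanoate (target), via dienone tautomer 10 (not isolated)
Conditions: Pd(O2CCF3)2 (5 mol%), 2-(dimethylamino)pyridine (10 mol%), TsOH·H2O (20 mol%), O2 (1 atm), DMSO, 80 °C
Reagents that add atoms: none
Why: Known aerobic dehydrogenation of cyclohexenones to phenols by divalent palladium: a palladium enolate forms at C5', β-hydride elimination from C6' gives the cross-conjugated dienone 10, which tautomerises at once to the phenol (erasing the C1' stereocentre), while O2 reoxidises zerovalent palladium.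

Compound list
1 | pentacosanoic acid | CCCCCCCCCCCCCCCCCCCCCCCCC(=O)O | starting material
2 | 1,4-butanediol | OCCCCO | starting material
3 | 4-hydroxybutyl pentacosanoate | CCCCCCCCCCCCCCCCCCCCCCCCC(=O)OCCCCO | intermediate
4 | 4-oxobutyl pentacosanoate | CCCCCCCCCCCCCCCCCCCCCCCCC(=O)OCCCC=O | intermediate
5 | methyl vinyl ketone (but-3-en-2-one) | CC(=O)C=C | starting material
6 | (E)-4-(diethylamino)but-3-en-1-yl pentacosanoate | CCCCCCCCCCCCCCCCCCCCCCCCC(=O)OCC/C=C/N(CC)CC | intermediate (not isolated)
7 | 3-formyl-6-oxoheptyl pentacosanoate (racemic) | CCCCCCCCCCCCCCCCCCCCCCCCC(=O)OCCC(C=O)CCC(C)=O | intermediate (not isolated)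
8 | 2-(2-hydroxy-4-oxocyclohexyl)ethyl pentacosanoate (racemic mixture of diastereomers) | CCCCCCCCCCCCCCCCCCCCCCCCC(=O)OCCC1CCC(=O)CC1O | intermediate (not isolated)
9 | 2-(4-oxocyclohex-2-en-1-yl)ethyl pentacosanoate (racemic) | CCCCCCCCCCCCCCCCCCCCCCCCC(=O)OCCC1C=CC(=O)CC1 | intermediate
10 | 2-(4-oxocyclohexa-2,5-dien-1-yl)ethyl pentacosanoate | CCCCCCCCCCCCCCCCCCCCCCCCC(=O)OCCC1C=CC(=O)C=C1 | intermediate (not isolated)
11 | 2-(4-hydroxyphenyl)ethyl pentacosanoate | CCCCCCCCCCCCCCCCCCCCCCCCC(=O)OCCc1ccc(O)cc1 | target

Total step count: 4
Longest linear sequence: 4 steps (1 → 3 → 4 → 9 → 11)

Steps most likely to fail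

Step 3. Self-aldol condensation of the free aldehyde, amine-initiated oligomerisation of the vinyl ketone, or a second Michael addition may outrun the desired mono-addition. The fallback sets out from 4 and returns at 9, and replaces the catalytic process by a stoichiometric, preformed Stork enamine, so that no free aldehyde is present during C–C bond formation. Aldehyde 4 is stirred with pyrrolidine (1.5 equiv) and K2CO3 in toluene from 0 °C to room temperature, filtered and evaporated to give crude (E)-4-(pyrrolidin-1-yl)but-3-en-1-yl pentacosanoate F1. This is treated with 5 in toluene at room temperature and then warmed with an aqueous AcOH/NaOAc buffer, which should hydrolyse the adduct to 7 and carry it through 8 to 9.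

Step 4. The palladium cycle may stall through aggregation to palladium black before conversion is complete, made worse by slow dissolution of the waxy substrate in DMSO. The fallback sets out from 9 and returns at 11, and uses ionic halogenation and dehydrohalogenation in place of metal-catalysed dehydrogenation. Enone 9 is heated with CuBr2 (2.2 equiv) and LiBr in MeCN/THF at reflux. This should brominate next to the carbonyl to give 2-(5-bromo-4-oxocyclohex-2-en-1-yl)ethyl pentacosanoate F2, which is not isolated, loses hydrogen bromide to give dienone 10 and tautomerises to 11.

Step 1. Statistical over-acylation may give the diester, and co-crystallisation of the waxy mono- and diester may make their separation lossy. The fallback sets out from 1 and returns at 4, bypassing 3 and step 2, with a mono-alcohol that cannot be acylated twice. Acid 1 is esterified with pent-4-en-1-ol (1.2 equiv; DIC, DMAP, CH2Cl2/THF, 35 °C) to give pent-4-en-1-yl pentacosanoate F3. Ozonolysis of its terminal alkene (O3, CH2Cl2, −40 °C or the lowest temperature at which the ester stays dissolved; then PPh3) should give aldehyde 4 directly.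

Further compounds
F1 | step 3 | (E)-4-(pyrrolidin-1-yl)but-3-en-1-yl pentacosanoate | CCCCCCCCCCCCCCCCCCCCCCCCC(=O)OCC/C=C/N1CCCC1
F2 | step 4 | 2-(5-bromo-4-oxocyclohex-2-en-1-yl)ethyl pentacosanoate (mixture of diastereomers) | CCCCCCCCCCCCCCCCCCCCCCCCC(=O)OCCC1C=CC(=O)C(Br)C1
F3 | step 1 | pent-4-en-1-yl pentacosanoate | CCCCCCCCCCCCCCCCCCCCCCCCC(=O)OCCCC=C
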